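Two amounts in this flask, both concentrations of starting material, carry the argument.

    solid substrate ⇌ starting material, rate k1*(cs1 - [starting material]) while solid is left; crystals form when [starting material] > cs1 (cs1 = 0.12 mM, k1 = 6.0 s⁻¹)
    free catalyst + impurity → spent catalyst (k2 = 7.2 × 10⁸ L mol⁻¹ s⁻¹)
    2 free catalyst ⇌ resting dimer, settled at all times (K3 = 4.9 × 10⁵ L mol⁻¹)
    starting material + reagent + free catalyst ⇌ product + free catalyst, rate k4*[starting material]*[reagent]*[free catalyst] forward; the back reaction follows from the equilibrium constant (K4 = 3700 L mol⁻¹, k4 = 1.6 × 10⁸ L² mol⁻² s⁻¹)

solid substrate 1.0 mM; reagent 0.600 equiv; free catalyst 0.1 mol%; impurity 0.14 µM; time 5.0 min

- a doubled species enters its step squared and goes two at a time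
- given per volume of solution although it is solid: solid substrate
- at the start none of the solid substrate is in solution
- what has only dissolved of solid substrate counts as not reacted
- the reaction counts as stopped when no species that holds the solid substrate changes by six tenths of a point or more over the second half of the time
- starting material means what is dissolved; the solid is not counted in it
- run time (flask): 5.0 min

- which holds at 5.0 min: what has brought the reaction to rest, or that it has not come to rest (for what has run out or reacted, a solid counts together with what of it has only dissolved) (the reagent has run out first / no working catalyst is left / it is still moving / forward and back rates have come level / all of the solid substrate has reacted)
- part of the solid substrate that has turned into other species by 5.0 min (what has only dissolved does not count)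
- the product standing at 5.0 min, as a percentage of the solid substrate charged
- the starting material standing at 5.0 min, as a percentage of the solid substrate charged

The first amount is the solubility, 0.12 mM. I freeze the dissolved starting material there, because while solid remains its dissolving half-life of 0.116 s is far shorter than the forward half-life of 0.12 min in step 4, the other concentrations as charged. With starting material frozen, step 4 is pseudo-first-order in reagent. The second amount is 0.270 mM, the inverse of the equilibrium constant of step 4: the level of starting material at which product and reagent stand equal. The catalyst stands on both sides of step 4, so it drops out of that balance.

Dividing the first amount by the second gives 0.444, the held ratio: product over reagent at balance, with starting material at its solubility. The impurity charge of 0.14 µM is smaller than the catalyst charge of 1.00 µM, and the forward half-life is short against the 5.0 min of the run, so I expect the flask to reach balance, which is thermodynamic control.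

A fraction 30.7% of the reagent then becomes product, which is 18.4% of the solid substrate charged. Counting the dissolved part too, the solid gives up 30.4% of its charge, less than it holds, so I expect solid to remain and the freeze to stand.

The forecast says forward and back rates have come level, with conversion 18.4%, product 18.4% and starting material 12%. Its ground: “The solid dissolves far faster than it reacts”.

The simulation gives forward and back rates have come level, with conversion 18.4%, product 18.4% and starting material 12.0%. In this flask, the largest change in the share of a substrate, an intermediate or a product over the second half of the time is 0.1 percentage points. Carried to the neighbour charged with 2.40 equiv of reagent, the held ratio again puts 30.7% of the reagent into product, which is 73.7% of the solid substrate charged. That neighbour stands at 73.8% product at 5.00 min, with 26% of its solid substrate left, solid or dissolved.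

Its constants are invented; the result is computed.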